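**Retrosynthetic overview**
1. 28 ⇐ diol 23: isobutyrate on the less hindered C4–OH, angelate last on the neopentyl C5–OH.
2. Seven-membered ring (C6–C7 bond, CMe2 quaternary carbon, C7–H): hydrogen-atom-transfer-initiated 7-exo addition of a tertiary radical to a cyclobutanone tosylhydrazone, with traceless loss of the hydrazone (19 ⇒ 22).
3. Four- and six-membered rings together: intramolecular vinylketene–alkene [2+2] of the farnesane-type acid 12 (bonds C1–C7 and C2–C8), steered by a silyloxy stereocentre at the future C11 ketone.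
4. Acyclic chain from three C5 units: two catalyst-controlled vinylogous Mukaiyama aldol additions of one senecioate dienolate (to prenal, then to enal 9); C5–O by a hydroxy-directed singlet-oxygen ene reaction.
5. Ring order: cyclobutane + cyclohexene (step 10), then cycloheptane (step 13).

Assumption and labels: the ester C/C=C(/C)C(=O)O is read as the (2Z)-2-methylbut-2-enoate (angelate); "target C-n" means the tricyclo[5.4.0.0^2,8]undecane locant of 28 (C11 ketone, C9=C10, C2 quaternary C–CH3, C4 O-isobutyryl, C5 O-angeloyl, C6 CMe2; C1, C2, C7, C8 form the cyclobutane).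

**Step 1**
Reactants: 1 methyl 3-methylbut-2-enoate
Product: 2 (1Z)-tert-butyl[(1-methoxy-3-methylbuta-1,3-dien-1-yl)oxy]dimethylsilane
Conditions: LiN(i-Pr)2, THF/DMPU, −78 °C; t-BuMe2SiCl, −78 → 0 °C
Reagents that add atoms: tert-butyldimethylsilyl chloride, CC(C)(C)[Si](C)(C)Cl
Why: γ-Deprotonation of the senecioate and O-silylation of the extended enolate (silyl ketene acetal formation) give the dienol ether that serves twice as the five-carbon nucleophile; no stereocentre is formed.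

**Step 2**
Reactants: 3 3-methylbut-2-enal; 2 (1Z)-tert-butyl[(1-methoxy-3-methylbuta-1,3-dien-1-yl)oxy]dimethylsilane
Product: 4 methyl (2E,5S)-5-hydroxy-3,7-dimethylocta-2,6-dienoate
Conditions: SiCl4 (1.1 equiv), chiral binaphthyldiamine bisphosphoramide (5 mol %, the enantiomer that directs Si-face attack), i-Pr2NEt (10 mol %), CH2Cl2, −78 °C; aqueous work-up
Reagents that add atoms: none
Why: Lewis-base-activated SiCl4 vinylogous Mukaiyama aldol reaction; γ-selective addition to the Si face of the enal carbonyl sets the carbinol that becomes target C4.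

**Step 3**
Reactants: 4 methyl (2E,5S)-5-hydroxy-3,7-dimethylocta-2,6-dienoate
Product: 6 methyl (2E,5S,6S)-5,6-dihydroxy-3,7-dimethylocta-2,7-dienoate, via allylic hydroperoxide 5 (not isolated)
Conditions: O2, hν (visible), tetraphenylporphyrin (cat.), CCl4, 0 °C; then PPh3
Reagents that add atoms: dioxygen, O=O
Why: Hydroxy-directed Schenck ene reaction of singlet oxygen on the electron-rich trisubstituted alkene (the enoate alkene is inert) is threo-selective, placing the new C–O (target C5) syn to the existing carbinol and leaving the isopropenyl group; PPh3 reduces the hydroperoxide.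

**Step 4**
Reactants: 6 methyl (2E,5S,6S)-5,6-dihydroxy-3,7-dimethylocta-2,7-dienoate
Product: 7 methyl (2E)-4-[(4S,5S)-2,2-dimethyl-5-(prop-1-en-2-yl)-1,3-dioxolan-4-yl]-3-methylbut-2-enoate
Conditions: Me2C(OMe)2, PPTS (cat.), CH2Cl2, 23 °C
Reagents that add atoms: 2,2-dimethoxypropane, COC(C)(C)OC
Why: Acetal exchange protects the threo diol as the trans-dioxolane; no stereocentre changes.

**Step 5**
Reactants: 7 methyl (2E)-4-[(4S,5S)-2,2-dimethyl-5-(prop-1-en-2-yl)-1,3-dioxolan-4-yl]-3-methylbut-2-enoate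
Product: 8 (2E)-4-[(4S,5S)-2,2-dimethyl-5-(prop-1-en-2-yl)-1,3-dioxolan-4-yl]-3-methylbut-2-en-1-ol
Conditions: i-Bu2AlH (2.2 equiv), CH2Cl2, −78 °C
Reagents that add atoms: none
Why: 1,2-Reduction of the enoate to the allylic alcohol with retention of the (E)-alkene.

**Step 6**
Reactants: 8 (2E)-4-[(4S,5S)-2,2-dimethyl-5-(prop-1-en-2-yl)-1,3-dioxolan-4-yl]-3-methylbut-2-en-1-ol
Product: 9 (2E)-4-[(4S,5S)-2,2-dimethyl-5-(prop-1-en-2-yl)-1,3-dioxolan-4-yl]-3-methylbut-2-enal
Conditions: MnO2 (15 equiv), CH2Cl2, 23 °C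
Reagents that add atoms: none
Why: Chemoselective allylic alcohol oxidation gives the (E)-enal without touching the isopropenyl group.

**Step 7**
Reactants: 9 (2E)-4-[(4S,5S)-2,2-dimethyl-5-(prop-1-en-2-yl)-1,3-dioxolan-4-yl]-3-methylbut-2-enal; 2 (1Z)-tert-butyl[(1-methoxy-3-methylbuta-1,3-dien-1-yl)oxy]dimethylsilane
Product: 10 methyl (2E,5S,6E)-8-[(4S,5S)-2,2-dimethyl-5-(prop-1-en-2-yl)-1,3-dioxolan-4-yl]-5-hydroxy-3,7-dimethylocta-2,6-dienoate
Conditions: SiCl4 (1.1 equiv), the same bisphosphoramide enantiomer (5 mol %), i-Pr2NEt (10 mol %), CH2Cl2, −78 °C; aqueous work-up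
Reagents that add atoms: none
Why: Second vinylogous Mukaiyama aldol reaction; catalyst-controlled Si-face addition sets the (5S) carbinol (future target C11), which later steers the cycloaddition and is then oxidized away.

**Step 8**
Reactants: 10 methyl (2E,5S,6E)-8-[(4S,5S)-2,2-dimethyl-5-(prop-1-en-2-yl)-1,3-dioxolan-4-yl]-5-hydroxy-3,7-dimethylocta-2,6-dienoate
Product: 11 methyl (2E,5S,6E)-8-[(4S,5S)-2,2-dimethyl-5-(prop-1-en-2-yl)-1,3-dioxolan-4-yl]-3,7-dimethyl-5-(triethylsilyloxy)octa-2,6-dienoate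
Conditions: Et3SiCl, imidazole, DMF, 0 °C
Reagents that add atoms: chlorotriethylsilane, CC[Si](Cl)(CC)CC
Why: Silyl ether protection of the secondary alcohol; configuration unchanged.

**Step 9**
Reactants: 11 methyl (2E,5S,6E)-8-[(4S,5S)-2,2-dimethyl-5-(prop-1-en-2-yl)-1,3-dioxolan-4-yl]-3,7-dimethyl-5-(triethylsilyloxy)octa-2,6-dienoate
Product: 12 (2E,5S,6E)-8-[(4S,5S)-2,2-dimethyl-5-(prop-1-en-2-yl)-1,3-dioxolan-4-yl]-3,7-dimethyl-5-(triethylsilyloxy)octa-2,6-dienoic acid
Conditions: LiOH, THF/MeOH/H2O, 40 °C; AcOH to pH 5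
Reagents that add atoms: lithium hydroxide, [Li+].[OH-]
Why: Ester saponification; silyl ether and acetonide are stable to base and to the buffered acidification.

**Step 10**
Reactants: 12 (2E,5S,6E)-8-[(4S,5S)-2,2-dimethyl-5-(prop-1-en-2-yl)-1,3-dioxolan-4-yl]-3,7-dimethyl-5-(triethylsilyloxy)octa-2,6-dienoic acid
Product: 15 (1R,4S,5R,7R)-7-{[(4S,5S)-2,2-dimethyl-5-(prop-1-en-2-yl)-1,3-dioxolan-4-yl]methyl}-7-methyl-2-methylidene-4-(triethylsilyloxy)bicyclo[3.1.1]heptan-6-one, via acid chloride 13 (not isolated), via vinylketene 14 (not isolated)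
Conditions: Me2C=C(Cl)NMe2, CH2Cl2, 0 → 23 °C; then slow addition to Et3N (3 equiv), toluene, 110 °C, 0.01 M
Reagents that add atoms: none
Why: Intramolecular vinylketene–alkene [2+2] cycloaddition (Snider type): Et3N removes HCl through the γ-methyl group to give the cross-conjugated ketene, whose carbonyl carbon (target C7) bonds to the less substituted alkene carbon (target C1) and whose α-carbon (target C8) bonds to the disubstituted one (target C2); suprafacial addition to the (E)-alkene puts CH3 syn and the dioxolanylmethyl arm anti to the three-carbon bridge, and the silyloxy stereocentre takes the side of the carbonyl bridge, which fixes the absolute sense of C1, C2 and C8.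

**Step 11**
Reactants: 15 (1R,4S,5R,7R)-7-{[(4S,5S)-2,2-dimethyl-5-(prop-1-en-2-yl)-1,3-dioxolan-4-yl]methyl}-7-methyl-2-methylidene-4-(triethylsilyloxy)bicyclo[3.1.1]heptan-6-one
Product: 17 N'-{7-[(4S,5S)-2,2-dimethyl-5-(prop-1-en-2-yl)-1,3-dioxolan-4-yl]methyl-4-hydroxy-7-methyl-2-methylidenebicyclo[3.1.1]heptan-6-ylidene}-4-methylbenzenesulfonohydrazide (ring stereocentres as in 15), via silyl ether tosylhydrazone 16 (not isolated)
Conditions: TsNHNH2 (1.05 equiv), PPTS (10 mol %), MeOH, 23 °C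
Reagents that add atoms: 4-methylbenzenesulfonohydrazide, NNS(=O)(=O)c1ccc(C)cc1
Why: Hydrazone condensation at the strained, non-enolizable cyclobutanone, with methanolysis of the triethylsilyl ether under the same mild acid; no stereocentre is touched.

**Step 12**
Reactants: 17 hydroxy tosylhydrazone (as named in step 11)
Product: 19 N'-[(1S,5R,7R)-7-{[(4S,5S)-2,2-dimethyl-5-(prop-1-en-2-yl)-1,3-dioxolan-4-yl]methyl}-4,7-dimethyl-2-oxobicyclo[3.1.1]hept-3-en-6-ylidene]-4-methylbenzenesulfonohydrazide, via deconjugated enone 18 (not isolated)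
Conditions: SO3·pyridine, DMSO, i-Pr2NEt, CH2Cl2, 0 °C; then DBU (0.2 equiv), 23 °C
Reagents that add atoms: none
Why: Parikh–Doering oxidation followed by base-mediated migration of the exocyclic double bond into conjugation gives the verbenone-type enone; it is run only after target C7 is a hydrazone, because a 2-acylcyclobutanone would be prone to retro-Claisen opening; the directing carbinol stereocentre is removed here.

**Step 13**
Reactants: 19 enone tosylhydrazone (as named in step 12)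
Product: 22 (1R,2R,4S,5S,7S,8R)-2,6,6,9-tetramethyl-4,5-(propane-2,2-diyldioxy)tricyclo[5.4.0.0^2,8]undec-9-en-11-one, via sulfonyl hydrazide 20 (not isolated), via alkyl diazene 21 (not isolated)
Conditions: Fe(acac)3 (30 mol %), PhSiH3 (2.5 equiv), EtOH, 60 °C, 0.005 M; then NaOAc·3H2O, 80 °C
Reagents that add atoms: none
Why: Proposed new method: Fe–H hydrogen-atom transfer to the isopropenyl CH2 gives the tertiary radical at target C6, which the arm on C2 can deliver only to the anti face of the C7 hydrazone carbon in a 7-exo addition (closes the seven-membered ring, creates the CMe2 quaternary carbon, sets C7); the N-radical is reduced to hydrazide 20, which loses sulfinate to give diazene 21 and then N2 to leave C7–H; the closest known reactions are iron-hydride HAT alkene–hydrazone couplings (five- and six-membered rings) and the Kabalka-type fragmentation of N-alkyl-N′-tosylhydrazines.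

**Step 14**
Reactants: 22 (1R,2R,4S,5S,7S,8R)-2,6,6,9-tetramethyl-4,5-(propane-2,2-diyldioxy)tricyclo[5.4.0.0^2,8]undec-9-en-11-one
Product: 23 (1R,2R,4S,5S,7S,8R)-4,5-dihydroxy-2,6,6,9-tetramethyltricyclo[5.4.0.0^2,8]undec-9-en-11-one
Conditions: AcOH/H2O (4:1), 50 °C
Reagents that add atoms: none
Why: Acid hydrolysis of the acetonide frees the trans-diol; both C–O bonds of the diol are retained.

**Step 15**
Reactants: 23 (1R,2R,4S,5S,7S,8R)-4,5-dihydroxy-2,6,6,9-tetramethyltricyclo[5.4.0.0^2,8]undec-9-en-11-one; 24 2-methylpropanoyl chloride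
Product: 25 (1R,2R,4S,5S,7S,8R)-5-hydroxy-2,6,6,9-tetramethyl-11-oxotricyclo[5.4.0.0^2,8]undec-9-en-4-yl 2-methylpropanoate
Conditions: pyridine, CH2Cl2, −20 °C (1.05 equiv of 24)
Reagents that add atoms: none
Why: Site-selective acylation: the C4–OH is flanked by CH2, whereas the C5–OH is neopentyl (next to CMe2) and reacts much more slowly.

**Step 16**
Reactants: 25 (1R,2R,4S,5S,7S,8R)-5-hydroxy-2,6,6,9-tetramethyl-11-oxotricyclo[5.4.0.0^2,8]undec-9-en-4-yl 2-methylpropanoate; 26 (2Z)-2-methylbut-2-enoic acid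
Product: 28 (1R,2R,4S,5S,7S,8R)-2,6,6,9-tetramethyl-4-(2-methylpropanoyloxy)-11-oxotricyclo[5.4.0.0^2,8]undec-9-en-5-yl (2Z)-2-methylbut-2-enoate, via mixed anhydride 27 (not isolated)
Conditions: 2,4,6-Cl3C6H2COCl, Et3N, toluene, 23 °C; then 25, 80 °C
Reagents that add atoms: none
Why: Yamaguchi-type mixed-anhydride esterification run without a nucleophilic catalyst, which acylates the hindered alcohol while keeping the (Z)-geometry of the angelate.

**Compound list**
1 | methyl 3-methylbut-2-enoate | COC(=O)C=C(C)C | starting material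
2 | (1Z)-tert-butyl[(1-methoxy-3-methylbuta-1,3-dien-1-yl)oxy]dimethylsilane | CO/C(O[Si](C)(C)C(C)(C)C)=C/C(C)=C | intermediate
3 | 3-methylbut-2-enal | CC(C)=CC=O | starting material
4 | methyl (2E,5S)-5-hydroxy-3,7-dimethylocta-2,6-dienoate | COC(=O)/C=C(\C)C[C@H](O)C=C(C)C | intermediate
5 | methyl (2E,5S,6S)-6-hydroperoxy-5-hydroxy-3,7-dimethylocta-2,7-dienoate | COC(=O)/C=C(\C)C[C@H](O)[C@@H](OO)C(C)=C | intermediate
6 | methyl (2E,5S,6S)-5,6-dihydroxy-3,7-dimethylocta-2,7-dienoate | COC(=O)/C=C(\C)C[C@H](O)[C@@H](O)C(C)=C | intermediate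
7 | methyl (2E)-4-[(4S,5S)-2,2-dimethyl-5-(prop-1-en-2-yl)-1,3-dioxolan-4-yl]-3-methylbut-2-enoate | COC(=O)/C=C(\C)C[C@@H]1OC(C)(C)O[C@H]1C(C)=C | intermediate
8 | (2E)-4-[(4S,5S)-2,2-dimethyl-5-(prop-1-en-2-yl)-1,3-dioxolan-4-yl]-3-methylbut-2-en-1-ol | OC/C=C(\C)C[C@@H]1OC(C)(C)O[C@H]1C(C)=C | intermediate
9 | (2E)-4-[(4S,5S)-2,2-dimethyl-5-(prop-1-en-2-yl)-1,3-dioxolan-4-yl]-3-methylbut-2-enal | O=C/C=C(\C)C[C@@H]1OC(C)(C)O[C@H]1C(C)=C | intermediate
10 | methyl (2E,5S,6E)-8-[(4S,5S)-2,2-dimethyl-5-(prop-1-en-2-yl)-1,3-dioxolan-4-yl]-5-hydroxy-3,7-dimethylocta-2,6-dienoate | COC(=O)/C=C(\C)C[C@H](O)/C=C(\C)C[C@@H]1OC(C)(C)O[C@H]1C(C)=C | intermediate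
11 | methyl (2E,5S,6E)-8-[(4S,5S)-2,2-dimethyl-5-(prop-1-en-2-yl)-1,3-dioxolan-4-yl]-3,7-dimethyl-5-(triethylsilyloxy)octa-2,6-dienoate | COC(=O)/C=C(\C)C[C@H](O[Si](CC)(CC)CC)/C=C(\C)C[C@@H]1OC(C)(C)O[C@H]1C(C)=C | intermediate
12 | (2E,5S,6E)-8-[(4S,5S)-2,2-dimethyl-5-(prop-1-en-2-yl)-1,3-dioxolan-4-yl]-3,7-dimethyl-5-(triethylsilyloxy)octa-2,6-dienoic acid | OC(=O)/C=C(\C)C[C@H](O[Si](CC)(CC)CC)/C=C(\C)C[C@@H]1OC(C)(C)O[C@H]1C(C)=C | intermediate
13 | acid chloride of 12 | ClC(=O)/C=C(\C)C[C@H](O[Si](CC)(CC)CC)/C=C(\C)C[C@@H]1OC(C)(C)O[C@H]1C(C)=C | intermediate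
14 | (5S,6E)-8-[(4S,5S)-2,2-dimethyl-5-(prop-1-en-2-yl)-1,3-dioxolan-4-yl]-7-methyl-3-methylidene-5-(triethylsilyloxy)octa-1,6-dien-1-one (vinylketene) | O=C=CC(=C)C[C@H](O[Si](CC)(CC)CC)/C=C(\C)C[C@@H]1OC(C)(C)O[C@H]1C(C)=C | intermediate
15 | (1R,4S,5R,7R)-7-{[(4S,5S)-2,2-dimethyl-5-(prop-1-en-2-yl)-1,3-dioxolan-4-yl]methyl}-7-methyl-2-methylidene-4-(triethylsilyloxy)bicyclo[3.1.1]heptan-6-one | C=C(C)[C@@H]1OC(C)(C)O[C@H]1C[C@@]2(C)[C@@H]3[C@@H](O[Si](CC)(CC)CC)CC(=C)[C@H]2C3=O | intermediate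
16 | tosylhydrazone of 15 at the cyclobutanone carbon (stereocentres as in 15) | C=C(C)[C@@H]1OC(C)(C)O[C@H]1C[C@@]2(C)[C@@H]3[C@@H](O[Si](CC)(CC)CC)CC(=C)[C@H]2C3=NNS(=O)(=O)c4ccc(C)cc4 | intermediate
17 | N'-{7-[(4S,5S)-2,2-dimethyl-5-(prop-1-en-2-yl)-1,3-dioxolan-4-yl]methyl-4-hydroxy-7-methyl-2-methylidenebicyclo[3.1.1]heptan-6-ylidene}-4-methylbenzenesulfonohydrazide (16 without the silyl group) | C=C(C)[C@@H]1OC(C)(C)O[C@H]1C[C@@]2(C)[C@@H]3[C@@H](O)CC(=C)[C@H]2C3=NNS(=O)(=O)c4ccc(C)cc4 | intermediate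
18 | β,γ-unsaturated ketone from 17 (carbinol oxidized to C=O, exocyclic methylidene still in place) | C=C(C)[C@@H]1OC(C)(C)O[C@H]1C[C@@]2(C)[C@@H]3C(=O)CC(=C)[C@H]2C3=NNS(=O)(=O)c4ccc(C)cc4 | intermediate
19 | N'-[(1S,5R,7R)-7-{[(4S,5S)-2,2-dimethyl-5-(prop-1-en-2-yl)-1,3-dioxolan-4-yl]methyl}-4,7-dimethyl-2-oxobicyclo[3.1.1]hept-3-en-6-ylidene]-4-methylbenzenesulfonohydrazide | C=C(C)[C@@H]1OC(C)(C)O[C@H]1C[C@@]2(C)[C@@H]3C(=O)C=C(C)[C@H]2C3=NNS(=O)(=O)c4ccc(C)cc4 | intermediate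
20 | 22 carrying NH–NHTs in place of H at target C7 (cyclized sulfonyl hydrazide) | CC1(C)O[C@@H]2[C@@H](O1)C[C@@]3(C)[C@@H]4C(=O)C=C(C)[C@H]3[C@]4(NNS(=O)(=O)c5ccc(C)cc5)C2(C)C | intermediate
21 | 22 carrying N=NH in place of H at target C7 (alkyl diazene) | CC1(C)O[C@@H]2[C@@H](O1)C[C@@]3(C)[C@@H]4C(=O)C=C(C)[C@H]3[C@]4(N=N)C2(C)C | intermediate
22 | (1R,2R,4S,5S,7S,8R)-2,6,6,9-tetramethyl-4,5-(propane-2,2-diyldioxy)tricyclo[5.4.0.0^2,8]undec-9-en-11-one | CC1(C)O[C@@H]2[C@@H](O1)C[C@@]3(C)[C@@H]4C(=O)C=C(C)[C@H]3[C@@H]4C2(C)C | intermediate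
23 | (1R,2R,4S,5S,7S,8R)-4,5-dihydroxy-2,6,6,9-tetramethyltricyclo[5.4.0.0^2,8]undec-9-en-11-one | O[C@@H]1[C@@H](O)C[C@@]2(C)[C@@H]3C(=O)C=C(C)[C@H]2[C@@H]3C1(C)C | intermediate
24 | 2-methylpropanoyl chloride | CC(C)C(Cl)=O | starting material
25 | (1R,2R,4S,5S,7S,8R)-5-hydroxy-2,6,6,9-tetramethyl-11-oxotricyclo[5.4.0.0^2,8]undec-9-en-4-yl 2-methylpropanoate | O[C@@H]1[C@@H](OC(=O)C(C)C)C[C@@]2(C)[C@@H]3C(=O)C=C(C)[C@H]2[C@@H]3C1(C)C | intermediate
26 | (2Z)-2-methylbut-2-enoic acid (angelic acid) | C/C=C(/C)C(=O)O | starting material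
27 | (2Z)-2-methylbut-2-enoic 2,4,6-trichlorobenzoic anhydride | C/C=C(/C)C(=O)OC(=O)c1c(Cl)cc(Cl)cc1Cl | intermediate
28 | (1R,2R,4S,5S,7S,8R)-2,6,6,9-tetramethyl-4-(2-methylpropanoyloxy)-11-oxotricyclo[5.4.0.0^2,8]undec-9-en-5-yl (2Z)-2-methylbut-2-enoate (CNP0286736.1) | C/C=C(/C)C(=O)O[C@@H]1[C@@H](OC(=O)C(C)C)C[C@@]2(C)[C@@H]3C(=O)C=C(C)[C@H]2[C@@H]3C1(C)C | target

**Totals**
Total steps: 16. Longest linear sequence: 16 (1 → 2 → 4 → … → 28; compounds 3, 24 and 26 enter as reactants).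

**Three steps most likely to fail**

Step 13 (radical ring closure). The 7-exo addition to a hindered cyclobutanone hydrazone may be slower than reduction of the tertiary radical by the metal hydride, which would give the uncyclized isopropyl compound. The fallback sets out from 19 and comes back to the route at 22. The isopropenyl group of 19 is first converted by Markovnikov hydrochlorination (Co(BF4)2·6H2O, salen-type ligand, t-BuOOH, PhSiH3, TsCl, EtOH) into the tertiary chloride F1. The ring closure is then run as a stannane chain at high dilution (Bu3SnH by syringe pump, AIBN, toluene, 110 °C), where the isolated radical precursor meets only a low, controlled concentration of hydrogen donor. The hydrazide formed is 20, which is fragmented with NaOAc·3H2O as in step 13 to give 22.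

Step 10 (ketene cycloaddition). The allylic silyloxy group lowers the nucleophilicity of the alkene, and vinylogous elimination of silanolate or the fused [3.2.0] regioisomer could compete. The fallback sets out from 12 and comes back at 15. The acid is converted through 13 and pyrrolidine into the pyrrolidine amide F2. Tf2O and 2,4,6-collidine in 1,2-dichloroethane at 80 °C generate the vinyl keteniminium ion, a much stronger electrophile than the ketene, whose intramolecular [2+2] cycloaddition gives the cyclobutaniminium triflate F3. Hydrolysis with aqueous NaHCO3 releases 15.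

Step 16 (angeloylation). The neopentyl C5–OH is hindered, and forcing conditions can isomerize the angelate to the tiglate. The fallback sets out from 23 and comes back at 28, reversing the order of esterification so that the hindered oxygen can be acylated as its alkoxide without risk of acyl migration. The less hindered hydroxyl of 23 is protected (4-methoxybenzyl trichloroacetimidate, La(OTf)3 cat.) as the mono(4-methoxybenzyl) ether F4. Angelic anhydride F5 is prepared from 26 with dicyclohexylcarbodiimide. The alkoxide of F4 (LiN(SiMe3)2, THF, −78 °C) is acylated with F5 to give the protected angelate F6. DDQ in wet CH2Cl2 gives the hydroxy angelate F7, and 24 with pyridine installs the isobutyrate to give 28.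

**Further compounds**
F1 | step 13 | 19 with the prop-1-en-2-yl group replaced by 2-chloropropan-2-yl (configuration unchanged) | CC(C)(Cl)[C@@H]1OC(C)(C)O[C@H]1C[C@@]2(C)[C@@H]3C(=O)C=C(C)[C@H]2C3=NNS(=O)(=O)c4ccc(C)cc4
F2 | step 10 | pyrrolidine amide of 12, 1-[(2E,5S,6E)-8-[(4S,5S)-2,2-dimethyl-5-(prop-1-en-2-yl)-1,3-dioxolan-4-yl]-3,7-dimethyl-5-(triethylsilyloxy)octa-2,6-dienoyl]pyrrolidine | O=C(/C=C(\C)C[C@H](O[Si](CC)(CC)CC)/C=C(\C)C[C@@H]1OC(C)(C)O[C@H]1C(C)=C)N2CCCC2
F3 | step 10 | pyrrolidinium-ylidene (cyclobutaniminium) triflate corresponding to ketone 15 | C=C(C)[C@@H]1OC(C)(C)O[C@H]1C[C@@]2(C)[C@@H]3[C@@H](O[Si](CC)(CC)CC)CC(=C)[C@H]2C3=[N+]4CCCC4.[O-]S(=O)(=O)C(F)(F)F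
F4 | step 16 | 23 as its C4 4-methoxybenzyl ether (C5–OH free) | O[C@@H]1[C@@H](OCc4ccc(OC)cc4)C[C@@]2(C)[C@@H]3C(=O)C=C(C)[C@H]2[C@@H]3C1(C)C
F5 | step 16 | (2Z)-2-methylbut-2-enoic anhydride (angelic anhydride) | C/C=C(/C)C(=O)OC(=O)C(/C)=C\C
F6 | step 16 | C5 angelate of F4 (C4 4-methoxybenzyl ether) | C/C=C(/C)C(=O)O[C@@H]1[C@@H](OCc4ccc(OC)cc4)C[C@@]2(C)[C@@H]3C(=O)C=C(C)[C@H]2[C@@H]3C1(C)C
F7 | step 16 | (1R,2R,4S,5S,7S,8R)-4-hydroxy-2,6,6,9-tetramethyl-11-oxotricyclo[5.4.0.0^2,8]undec-9-en-5-yl (2Z)-2-methylbut-2-enoate | C/C=C(/C)C(=O)O[C@@H]1[C@@H](O)C[C@@]2(C)[C@@H]3C(=O)C=C(C)[C@H]2[C@@H]3C1(C)C
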